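A small charge of catalyst, 0.50 mM in each flask, turns starting material and dissolved coupling partner into target, and one number can follow that work.

in all of them: catalyst 0.50 mM

| charge | starting material | second substrate | gas | temperature | remark | time |
|---|---|---|---|---|---|---|
| winter | 10 mM | 40 mM (fed, over 2.5 min) | 1.7 mM (held) | 25 °C | run made earlier |  |
| epsilon | 20 mM | 40.0 mM (fed, over 2.5 min) | 1.7 mM (held) | 25 °C |  | 5.0 min |
| beta | 20 mM | 40.0 mM | 1.7 mM | −5 °C | everything together at the start | 8.0 min |

winter run (percent of the starting material charged): time / s: target / % = 10.0: 2.6; 15.0: 6.3; 25.0: 10.0; 30.0: 11.1; 40.0: 14.5; 50.0: 18.1; 60.0: 21.2

(each reading ± 1 percentage point)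

- what is said of target includes idle complex
- at the start none of coupling partner is dissolved
- candidate steps: starting material + coupling partner + catalyst -> catalyst + target; second substrate + coupling partner + catalyst -> catalyst + second product; gas <-> coupling partner; catalyst + target <-> idle complex
- the earlier runs do not show what temperature does; that part of a forecast is a guess

- the winner by amount of target, in percent of the starting material charged; "neither" if no more than 2 percentage points parts them (epsilon / beta / neither)
- how much target is there at the end, in percent of the starting material charged: epsilon
- how much target is there at the end, in percent of the starting material charged: beta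

The winter run's first and last readings give

10 mM × (21.2% − 2.6%) / (60.0 s − 10.0 s) = 0.0372 mM/s

This is the target flow: the concentration of target made per second. A percentage of target is then the flow times the time, divided by the charge of starting material.

In the first instants no coupling partner is dissolved, yet the winter run already reads 2.6% at 10.0 s, so the wait is short against epsilon's 5.0 min. In the middle the feed brings second substrate, 16.0 mM by 60.0 s in the winter run, and a dissolved coupling partner has two exits, target or second product. The winter readings do not give the odds between them. Later, target can hold catalyst as idle complex (product inhibition), which these readings cannot separate from target.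

The reckoning here assumes that the flow does not change with the charge. For epsilon that gives

flow × 5.0 min / 20 mM = 55.8%

This is above the forecast's figure. For beta the same flow gives 89.3%, but that holds at the winter temperature, and the flow at −5 °C is a guess. With equal charges, beta's percentage matches epsilon's at a mean flow 0.625 times epsilon's.

The forecast names epsilon as winner, with 50% (33% to 66%) for epsilon and 22% (8% to 42%) for beta, whose cold it treats as a step “which I guess slows the chemistry about fivefold”.

The simulation gives epsilon as winner, with 51.3% for epsilon and 42.2% for beta.

    starting material + coupling partner + catalyst → catalyst + target (k = 25000 /M²/s, Ea = 12.0 kJ/mol)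
    second substrate + coupling partner + catalyst → catalyst + second product (k = 6900 /M²/s, Ea = 10.0 kJ/mol)
    gas ⇌ coupling partner, rate k3*(csat - [coupling partner]) (kL = 0.0400 /s)
    catalyst + target ⇌ idle complex, settled at all times (K = 150 /M, ΔH = −44.0 kJ/mol)
    (constants at 25 °C)

Epsilon's mean flow is 0.0342 mM/s, against the 0.0372 mM/s read from the winter run. Beta's is 0.0176 mM/s, which is 0.515 of epsilon's and below the 0.625 needed to draw level, though beta ends 20 percentage points above the forecast. The neighbouring flask is beta with 80 mM of starting material. Beta's flow held there gives 10.5%, but the neighbouring flask ends at 20.6%, a mean flow of 0.0343 mM/s, twice beta's.

The runs are calculated with constants of no real substance; scatter was added.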